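All runs are calculated from invented constants; the scatter is artificial.

A flask that consumes no target and makes it at a pace blind to target cannot lose a lead, yet Saturday's flask, charged like Monday's plus 24.0 mM of target, ends 11.5 mM above Monday's at 85 min, a smaller lead than the one it began with. I read that gap as the added target still surviving, a pool draining with its own time constant, so its loss constant is 0.00866 min⁻¹. Monday's first reading gives a making constant, target per minute per mM of starting material charged, of 0.0122 min⁻¹. Their quotient, a reading that carries the scatter of these readings, is 0.707, and this is the loss ratio (a selectivity factor), the turnovers of the target pool per turnover of the starting material.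

| flask | starting material | partner | target | time |
|---|---|---|---|---|
| Monday's | 80.0 mM | 120 mM |  |  |
| Sunday's | 32.0 mM | 72.0 mM |  |  |
| Saturday's | 80.0 mM | 120 mM | 24.0 mM |  |
| Thursday's | 80.0 mM | 180 mM |  |  |
| Wednesday's | 80.0 mM | 290 mM |  | 85 min |

| run | time / min | [target] / mM |
|---|---|---|
| Monday's run | 4.8 | 4.7 |
| Monday's run | 15 | 12.7 |
| Monday's run | 28 | 20.7 |
| Monday's run | 44 | 26.2 |
| Monday's run | 63 | 30.8 |
| Monday's run | 85 | 33.6 |
| Sunday's run | 4.8 | 0.3 |
| Sunday's run | 15 | 5.2 |
| Sunday's run | 28 | 7.3 |
| Sunday's run | 44 | 9.8 |
| Sunday's run | 63 | 11.2 |
| Sunday's run | 85 | 13.1 |
| Saturday's run | 4.8 | 27.4 |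
| Saturday's run | 15 | 34.4 |
| Saturday's run | 28 | 38.5 |
| Saturday's run | 44 | 42.4 |
| Saturday's run | 63 | 44.5 |
| Saturday's run | 85 | 45.1 |
| Thursday's run | 4.8 | 6.3 |
| Thursday's run | 15 | 15.8 |
| Thursday's run | 28 | 23.9 |
| Thursday's run | 44 | 29.9 |
| Thursday's run | 63 | 33.0 |
| Thursday's run | 85 | 34.1 |

(readings scatter by 0.4 mM)

- apparent order in [partner] of the starting rate, round the charge of the Monday's run (the rate where two percent of its starting material have turned into target)
- apparent order in [starting material] of the starting rate, round the charge of the Monday's run (the rate where two percent of its starting material have turned into target) (one fixed amount of target, the same in the runs compared)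
- target in the Wednesday's run at 85 min, as a share of the starting material charged

- Overall: starting material + partner -> target.
- Constant volume, constant temperature.
- A reading of a species includes what of it is bound.
- "The second partner" is partner.
- An order is taken over about fifteen percent of the charge, up and down.

I assume that partner speeds both turnovers alike, so it changes the clock and leaves the ratio alone. Then I treat the flask as two tanks in series, the first emptying at one turn per turn and the second at the loss ratio. Monday against Thursday at 15 min gives a partner order of 0.539. For the starting material I take order one, as an assumption; Sunday's flask differs from Monday's in partner as well, and its first two readings are 0.3 mM and 5.2 mM.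

So I reckon that Wednesday's clock runs 1.61 times Monday's, and that Wednesday's curve starts at a slope of 1.57 mM min⁻¹. The two tanks put its top at 1.18 turns, which is 60.1 min, with a peak share of 43.3 % of the charge. By 85 min I reckon that Wednesday's flask has run 1.67 turns, and that its curve has sagged to 40.5 %, less than the peak share.

The forecast gives 0.8, 0.6 and 39 %, and its ground for the plateaus is that “the catalyst or active species appears to die”. My orders differ from both of its orders, and my share lies close to its share.

The flask gives orders of 0.54 and 1.0, and 38.7 % for Wednesday's run, less than my reckoned peak share of 43.3 %.

starting material ⇌ intermediate (0.2640 min⁻¹, 2.346 min⁻¹); intermediate + partner → target (4.836 M⁻¹ min⁻¹); 2 partner ⇌ idle reagent dimer, settled at all times (53.50 M⁻¹); target + partner → side product (0.3528 M⁻¹ min⁻¹) The starting material goes to the intermediate and back, and the intermediate takes up partner to give target, while partner stands in balance with the idle reagent dimer; alongside, from the first target on, target takes up partner to give side product. Sunday's flask, taken on the same loss ratio and on a clock slower than Monday's, comes to 0.790 turns at 85 min, so the two tanks give 40.3 %, and Sunday's reading is 40.9 % of its charge.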